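The γ-butyrolactone ring carries a benzylic group on each of its adjacent stereocentres C3 and C4, and its OCH2 carbon C5 can be read as the stump of a cleaved alkene. The chain O=C2–C3–C4–C5 is thus the mark of a γ,δ-unsaturated acid, so the route disconnects C3–C4, the bond joining the two C6–C3 units, by an Ireland–Claisen rearrangement. In a single operation this step forges that C–C bond and sets both stereocentres by chirality transfer from a secondary allylic carbinol, which is excised afterwards. Its precursor is an acyclic ester with one stereocentre, assembled from O-benzyl dihydroisoferulic acid and an (R,E)-allylic alcohol derived from methyl eugenol.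

Key step: step 5

Remark: (R)-but-3-en-2-ol is assumed to be bought in high enantiomeric purity, since it is the only source of chirality. Lactone atoms are numbered O1, C2 (carbonyl), C3, C4, C5; open-chain acids are numbered from the carboxyl carbon.

Step 1
Reactants: 1 methyl eugenol; 2 (R)-but-3-en-2-ol
Product: 3 (2R,3E)-5-(3,4-dimethoxyphenyl)pent-3-en-2-ol
Conditions: RuCl2(H2IMes)(=CH-C6H4-2-OiPr) (second-generation Hoveyda–Grubbs catalyst, H2IMes = 1,3-dimesitylimidazolidin-2-ylidene, 3 mol %), 1,4-benzoquinone (10 mol %), 1 (3 equiv), CH2Cl2, 40 °C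
Reagents that add atoms: none
Why: Ruthenium-carbene olefin cross-metathesis of a terminal allylbenzene with a hindered secondary allylic alcohol should deliver the cross product with the thermodynamically favoured (E)-geometry, 1,4-benzoquinone scavenging ruthenium hydrides that would shift the double bond, and the carbinol stereocentre is not involved.

Step 2
Reactants: 4 isoferulic acid
Product: 5 3-(3-hydroxy-4-methoxyphenyl)propanoic acid
Conditions: H2 (1 atm), 10% Pd/C, EtOAc/MeOH, rt
Reagents that add atoms: none
Why: Heterogeneous catalytic hydrogenation saturates the cinnamic C=C bond selectively, leaving the arene, the phenol and the carboxylic acid untouched.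

Step 3
Reactants: 5 3-(3-hydroxy-4-methoxyphenyl)propanoic acid; 6 benzyl bromide
Product: 8 3-[3-(benzyloxy)-4-methoxyphenyl]propanoic acid, via benzyl ester 7 (not isolated)
Conditions: 6 (2.3 equiv), K2CO3, DMF, 60 °C; then LiOH, THF/H2O, 50 °C; aq. HCl to pH 2
Reagents that add atoms: lithium hydroxide, [Li+].[OH-] (its oxygen ends up in the carboxyl group of 8)
Why: Williamson O-alkylation of both the phenoxide and the carboxylate is followed by saponification, which cleaves only the benzyl ester because the aryl benzyl ether is inert to hydroxide.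

Step 4
Reactants: 3 (2R,3E)-5-(3,4-dimethoxyphenyl)pent-3-en-2-ol; 8 3-[3-(benzyloxy)-4-methoxyphenyl]propanoic acid
Product: 9 (2R,3E)-5-(3,4-dimethoxyphenyl)pent-3-en-2-yl 3-[3-(benzyloxy)-4-methoxyphenyl]propanoate
Conditions: DCC, DMAP (10 mol %), CH2Cl2, 0 °C to rt
Reagents that add atoms: none
Why: Steglich esterification activates the acid as an O-acylisourea and then an acylpyridinium ion, so the carbinol C–O bond is never broken and the (R) configuration and the (E)-alkene are retained.

Step 5
Reactants: 9 (2R,3E)-5-(3,4-dimethoxyphenyl)pent-3-en-2-yl 3-[3-(benzyloxy)-4-methoxyphenyl]propanoate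
Product: 12 (2R,3S,E)-2-[3-(benzyloxy)-4-methoxybenzyl]-3-(3,4-dimethoxybenzyl)hex-4-enoic acid, via Z-silyl ketene acetal 10 (not isolated), via trimethylsilyl ester 11 (not isolated)
Conditions: LiN(iPr)2 (1.3 equiv), THF/DMPU (4:1), −78 °C; Me3SiCl (1.5 equiv), −78 °C to rt, then 50 °C; 1 M HCl, rt
Reagents that add atoms: chlorotrimethylsilane, C[Si](C)(C)Cl (its Me3Si group is present in 10 and 11 only and is lost on work-up)
Why: LiN(iPr)2 in the presence of DMPU removes a proton from the only acidic CH2 through an open transition state and gives the enolate with the arylmethyl group cis to the oxyanion, O-silylation fixes this as the (Z)-silyl ketene acetal 10, and on warming 10 undergoes a concerted suprafacial [3,3]-sigmatropic shift through a six-membered chair in which the bond between the acetal α-carbon and the distal alkene carbon (C3–C4 of the future lactone) forms as the allylic C–O bond breaks. The closest known reaction type is the Ireland–Claisen rearrangement of esters of enantioenriched secondary (E)-allylic alcohols with solvent-controlled enolate geometry. No ring is closed; the only cyclic array is the transient chair. The stereocentre at acid C3 (lactone C4) is controlled by the (R)-carbinol, whose methyl group takes the equatorial position so that the new bond forms on a single face of the (E)-alkene and an (E)-propenyl group emerges, and the stereocentre at acid C2 (lactone C3) is controlled by the acetal geometry, the Z isomer placing the arylmethyl group equatorial and leading to the syn (2R,3S) acid. The step needs facial selectivity on the alkene and syn diastereoselectivity; the first is secured by the equatorial preference of the carbinol methyl group and the second by pairing the (Z)-acetal with the (E)-alkene, any anti isomer being correctable later because lactone C3 is epimerizable whereas C4 is not.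

Step 6
Reactants: 12 (2R,3S,E)-2-[3-(benzyloxy)-4-methoxybenzyl]-3-(3,4-dimethoxybenzyl)hex-4-enoic acid
Product: 15 (2R,3R)-2-[3-(benzyloxy)-4-methoxybenzyl]-4-(3,4-dimethoxyphenyl)-3-(hydroxymethyl)butanoic acid, via ozonide 13 (not isolated), via aldehyde 14 (not isolated)
Conditions: O3/O2, CH2Cl2, −78 °C, Sudan Red 7B end point; N2 purge; NaBH4 (excess), MeOH, −78 to 0 °C; aq. NaHSO4 to pH 3, EtOAc; crude 15 used directly
Reagents that add atoms: ozone, [O-][O+]=O
Why: Ozonolysis (1,3-dipolar cycloaddition then Criegee rearrangement) should cleave the isolated disubstituted alkene much faster than the arenes when stopped at the dye end point, and borohydride reduction of the ozonide in the cold converts the epimerizable aldehyde 14 into the alcohol as it forms, so the stereocentres are preserved while the propenyl terminus leaves as ethanol.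

Step 7
Reactants: 15 (2R,3R)-2-[3-(benzyloxy)-4-methoxybenzyl]-4-(3,4-dimethoxyphenyl)-3-(hydroxymethyl)butanoic acid
Product: 16 (3R,4R)-3-[3-(benzyloxy)-4-methoxybenzyl]-4-(3,4-dimethoxybenzyl)dihydrofuran-2(3H)-one (O-benzyl prestegane A)
Conditions: pTsOH·H2O (5 mol %), toluene, 50 °C; then DBU (1 equiv), toluene, 80 °C
Reagents that add atoms: none
Why: Acid-catalysed intramolecular esterification closes the γ-lactone by 5-exo-trig attack of the primary alcohol on the carboxyl group, and reversible enolization with DBU, which can touch only C3, should drain any cis isomer into the more stable trans-3,4-disubstituted lactone.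

Step 8
Reactants: 16 (3R,4R)-3-[3-(benzyloxy)-4-methoxybenzyl]-4-(3,4-dimethoxybenzyl)dihydrofuran-2(3H)-one
Product: 17 prestegane A, (3R,4R)-4-(3,4-dimethoxybenzyl)-3-(3-hydroxy-4-methoxybenzyl)dihydrofuran-2(3H)-one
Conditions: H2 (1 atm), 10% Pd/C, EtOAc/EtOH, rt
Reagents that add atoms: none
Why: Palladium-catalysed hydrogenolysis cleaves the benzylic C–O bond of the aryl benzyl ether, while the lactone, the methyl ethers and both stereocentres are inert under these neutral conditions.

Compound list

1 | methyl eugenol (4-allyl-1,2-dimethoxybenzene) | C=CCc1ccc(OC)c(OC)c1 | starting material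
2 | (R)-but-3-en-2-ol | C[C@@H](O)C=C | starting material
3 | (2R,3E)-5-(3,4-dimethoxyphenyl)pent-3-en-2-ol | C[C@@H](O)/C=C/Cc1ccc(OC)c(OC)c1 | intermediate
4 | isoferulic acid, (E)-3-(3-hydroxy-4-methoxyphenyl)prop-2-enoic acid | COc1ccc(/C=C/C(=O)O)cc1O | starting material
5 | 3-(3-hydroxy-4-methoxyphenyl)propanoic acid | COc1ccc(CCC(=O)O)cc1O | intermediate
6 | benzyl bromide | BrCc1ccccc1 | starting material
7 | benzyl 3-[3-(benzyloxy)-4-methoxyphenyl]propanoate | COc1ccc(CCC(=O)OCc2ccccc2)cc1OCc1ccccc1 | intermediate
8 | 3-[3-(benzyloxy)-4-methoxyphenyl]propanoic acid | COc1ccc(CCC(=O)O)cc1OCc1ccccc1 | intermediate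
9 | (2R,3E)-5-(3,4-dimethoxyphenyl)pent-3-en-2-yl 3-[3-(benzyloxy)-4-methoxyphenyl]propanoate | COc1ccc(CCC(=O)O[C@H](C)/C=C/Cc2ccc(OC)c(OC)c2)cc1OCc1ccccc1 | intermediate
10 | (Z)-O-trimethylsilyl ketene acetal of 9, arylmethyl group cis to OSiMe3, (R)-carbinol and (E)-alkene unchanged | COc1ccc(C/C=C(\O[Si](C)(C)C)O[C@H](C)/C=C/Cc2ccc(OC)c(OC)c2)cc1OCc1ccccc1 | intermediate
11 | trimethylsilyl (2R,3S,E)-2-[3-(benzyloxy)-4-methoxybenzyl]-3-(3,4-dimethoxybenzyl)hex-4-enoate | COc1ccc(C[C@@H](C(=O)O[Si](C)(C)C)[C@H](/C=C/C)Cc2ccc(OC)c(OC)c2)cc1OCc1ccccc1 | intermediate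
12 | (2R,3S,E)-2-[3-(benzyloxy)-4-methoxybenzyl]-3-(3,4-dimethoxybenzyl)hex-4-enoic acid (syn acid) | COc1ccc(C[C@@H](C(=O)O)[C@H](/C=C/C)Cc2ccc(OC)c(OC)c2)cc1OCc1ccccc1 | intermediate
13 | secondary ozonide of 12, a 5-methyl-1,2,4-trioxolan-3-yl group in place of the propenyl group (mixture at the trioxolane carbons) | COc1ccc(C[C@@H](C(=O)O)[C@H](C2OOC(C)O2)Cc2ccc(OC)c(OC)c2)cc1OCc1ccccc1 | intermediate
14 | (2R,3R)-2-[3-(benzyloxy)-4-methoxybenzyl]-3-(3,4-dimethoxybenzyl)-4-oxobutanoic acid | COc1ccc(C[C@@H](C(=O)O)[C@H](C=O)Cc2ccc(OC)c(OC)c2)cc1OCc1ccccc1 | intermediate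
15 | (2R,3R)-2-[3-(benzyloxy)-4-methoxybenzyl]-4-(3,4-dimethoxyphenyl)-3-(hydroxymethyl)butanoic acid | COc1ccc(C[C@@H](C(=O)O)[C@H](CO)Cc2ccc(OC)c(OC)c2)cc1OCc1ccccc1 | intermediate
16 | (3R,4R)-3-[3-(benzyloxy)-4-methoxybenzyl]-4-(3,4-dimethoxybenzyl)dihydrofuran-2(3H)-one | COc1ccc(C[C@H]2C(=O)OC[C@@H]2Cc2ccc(OC)c(OC)c2)cc1OCc1ccccc1 | intermediate
17 | prestegane A, (3R,4R)-4-(3,4-dimethoxybenzyl)-3-(3-hydroxy-4-methoxybenzyl)dihydrofuran-2(3H)-one | COc1ccc(C[C@H]2C(=O)OC[C@@H]2Cc2ccc(OC)c(OC)c2)cc1O | target

Total step count: 8. Longest linear sequence: 7 steps (isoferulic acid 4 to 17 through steps 2, 3, 4, 5, 6, 7 and 8).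

Steps most likely to fail

Step 5. The enolization may not be fully geometry-selective, and the ketene acetal may be C-silylated or hydrolysed before it rearranges, which would give low conversion and diastereomer mixtures. The fallback sets out from allylic alcohol 3 and comes back at lactone 16. Heating 3 with trimethyl orthoacetate and catalytic propanoic acid (Johnson–Claisen rearrangement) uses the same chair and the same chirality transfer but has no α-substituent, so no enolate geometry needs control; it should give methyl (R,E)-3-(3,4-dimethoxybenzyl)hex-4-enoate F1. Ozonolysis with NaBH4 reduction should give methyl (R)-4-(3,4-dimethoxyphenyl)-3-(hydroxymethyl)butanoate F2, which closes under acid catalysis to (R)-4-(3,4-dimethoxybenzyl)dihydrofuran-2(3H)-one F3. Its lithium enolate (LiN(SiMe3)2, THF, −78 °C) is alkylated with 3-(benzyloxy)-4-methoxybenzyl bromide F4, prepared from the commercial benzyl alcohol with PBr3. Attack anti to the C4 substituent should give the trans lactone 16 directly.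

Step 1. Double-bond migration in the allylbenzene partner, self-metathesis and incomplete E selectivity may occur. Any (Z)-alkene carried forward would relay the opposite configuration in step 5 and erode enantiopurity. The fallback sets out from 2 and comes back at 3, and avoids metathesis altogether. Silylation of 2 (tBuMe2SiCl, imidazole) gives (R)-tert-butyl(but-3-en-2-yloxy)dimethylsilane F5, and ozonolysis with PPh3 work-up gives (R)-2-(tert-butyldimethylsilyloxy)propanal F6. Separately, commercial 2-(3,4-dimethoxyphenyl)ethanol is converted by Mitsunobu reaction with 1-phenyl-1H-tetrazole-5-thiol (PPh3, diisopropyl azodicarboxylate) into 5-{[2-(3,4-dimethoxyphenyl)ethyl]sulfanyl}-1-phenyl-1H-tetrazole F7, which is oxidized with mCPBA to 5-{[2-(3,4-dimethoxyphenyl)ethyl]sulfonyl}-1-phenyl-1H-tetrazole F8. Julia–Kocienski olefination of F6 with the anion of F8 (KN(SiMe3)2, 1,2-dimethoxyethane, −60 °C to rt) should give tert-butyl{[(2R,3E)-5-(3,4-dimethoxyphenyl)pent-3-en-2-yl]oxy}dimethylsilane F9, and Bu4NF in THF removes the silyl group to return 3.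

Step 6. Ozone may over-oxidize the electron-rich arenes or the benzyl ether, and the transient aldehyde may epimerize at its α-carbon before it is reduced, which would end as loss of enantiopurity after the C3 equilibration. The fallback sets out from acid 12 and comes back at aldehyde 14. Dihydroxylation with catalytic OsO4 and N-methylmorpholine N-oxide in aqueous acetone containing NaHCO3 (so that the product stays a carboxylate and does not lactonize) should give (2R,3R)-2-[3-(benzyloxy)-4-methoxybenzyl]-3-(3,4-dimethoxybenzyl)-4,5-dihydroxyhexanoic acid F10 as a mixture at C4 and C5. NaIO4 at 0 °C cleaves the diol to 14, and NaBH4 added to the same flask reduces 14 to 15 as in step 6.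

Further compounds

F1 | step 5 | methyl (R,E)-3-(3,4-dimethoxybenzyl)hex-4-enoate | COC(=O)C[C@H](/C=C/C)Cc1ccc(OC)c(OC)c1
F2 | step 5 | methyl (R)-4-(3,4-dimethoxyphenyl)-3-(hydroxymethyl)butanoate | COC(=O)C[C@H](CO)Cc1ccc(OC)c(OC)c1
F3 | step 5 | (R)-4-(3,4-dimethoxybenzyl)dihydrofuran-2(3H)-one | O=C1C[C@@H](Cc2ccc(OC)c(OC)c2)CO1
F4 | step 5 | 3-(benzyloxy)-4-methoxybenzyl bromide | COc1ccc(CBr)cc1OCc1ccccc1
F5 | step 1 | (R)-tert-butyl(but-3-en-2-yloxy)dimethylsilane | C[C@@H](O[Si](C)(C)C(C)(C)C)C=C
F6 | step 1 | (R)-2-(tert-butyldimethylsilyloxy)propanal | C[C@@H](O[Si](C)(C)C(C)(C)C)C=O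
F7 | step 1 | 5-{[2-(3,4-dimethoxyphenyl)ethyl]sulfanyl}-1-phenyl-1H-tetrazole | COc1ccc(CCSc2nnnn2-c2ccccc2)cc1OC
F8 | step 1 | 5-{[2-(3,4-dimethoxyphenyl)ethyl]sulfonyl}-1-phenyl-1H-tetrazole | COc1ccc(CCS(=O)(=O)c2nnnn2-c2ccccc2)cc1OC
F9 | step 1 | tert-butyl{[(2R,3E)-5-(3,4-dimethoxyphenyl)pent-3-en-2-yl]oxy}dimethylsilane | C[C@@H](O[Si](C)(C)C(C)(C)C)/C=C/Cc1ccc(OC)c(OC)c1
F10 | step 6 | (2R,3R)-2-[3-(benzyloxy)-4-methoxybenzyl]-3-(3,4-dimethoxybenzyl)-4,5-dihydroxyhexanoic acid (mixture at C4 and C5) | COc1ccc(C[C@@H](C(=O)O)[C@H](C(O)C(C)O)Cc2ccc(OC)c(OC)c2)cc1OCc1ccccc1
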